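**Plan**
1. Retrosynthesis: the five O–CH3 bonds are cut last. The 8-chloro isoflavone is opened at C2 (the one-carbon unit between O1 and C3) and at C4–C4a, giving an arylacetic acid and 2-chloro-3,5-dimethoxyphenol.
2. The 8-aryloxy isoflavone is cut at C4–C4a (acylation by a (Z)-3-aryloxy-2-arylacrylic acid), then at O1–C2 (phenol plus enol tosylate) and at the diaryl ether C–O bond (phenol plus aryl iodide).
3. Enabling feature: in this unit O1 on C8a and the ether oxygen on C8 are adjacent on ring A. The phenol carrying the aryloxy group ortho therefore has a single free ortho carbon, the future C4a, and closing ring C there can only give the 8-aryloxy pattern.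
4. Forward order: ring A catechol monoether (Dakin) → diaryl ether → aryl enol ether → ring C of the aryloxy isoflavone → arylacetic acid → deoxybenzoin with the chlorophenol → ring C of the chloro isoflavone → global demethylation.
5. Stereochemistry: the target has no stereocentre. The only stereo-element on the way is the Z geometry of the acrylate, set by chelation-controlled enol tosylation and kept in the vinylic substitution.

Key step: step 10

Remark: methyl (4-iodophenyl)acetate is taken as purchasable, and any E isomer of the aryloxyacrylate is expected to converge in the acidic ring closure by reversible C-protonation of the enol ether.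

**Route**

Step 1
Reactants: 1 2-hydroxy-4,6-dimethoxybenzaldehyde
Product: 2 2-(benzyloxy)-4,6-dimethoxybenzaldehyde
Conditions: BnBr, K2CO3, DMF, 60 °C
Reagents that add atoms: benzyl bromide, BrCc1ccccc1
Why: Williamson ether synthesis on the phenoxide should mask the oxygen that later becomes O1 as a benzyl ether, which can be removed by hydrogenolysis at a stage where no chlorine is present.

Step 2
Reactants: 2 2-(benzyloxy)-4,6-dimethoxybenzaldehyde
Product: 4 2-(benzyloxy)-4,6-dimethoxyphenol, via aryl formate 3 (not isolated)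
Conditions: mCPBA, CH2Cl2, 0 °C → rt; then K2CO3 (cat.), MeOH, rt
Reagents that add atoms: 3-chloroperoxybenzoic acid (mCPBA), OOC(=O)c1cccc(Cl)c1
Why: Dakin-type Baeyer–Villiger oxidation, in which the electron-rich aryl group migrates in the Criegee adduct to give the formate, and mild methanolysis should then release the phenol flanked by the benzyloxy and methoxy groups.

Step 3
Reactants: 4 2-(benzyloxy)-4,6-dimethoxyphenol, 5 methyl (4-iodophenyl)acetate
Product: 6 methyl {4-[2-(benzyloxy)-4,6-dimethoxyphenoxy]phenyl}acetate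
Conditions: CuI (10 mol %), picolinic acid (20 mol %), K3PO4, DMSO, 90 °C, argon
Reagents that add atoms: none
Why: Ullmann-type copper-catalysed diaryl ether coupling with a picolinate ligand accepts di-ortho-substituted phenols, and the oxidant-free conditions should spare the oxidation-prone phenol and the methyl ester.

Step 4
Reactants: 6 methyl {4-[2-(benzyloxy)-4,6-dimethoxyphenoxy]phenyl}acetate
Product: 7 methyl [4-(2-hydroxy-4,6-dimethoxyphenoxy)phenyl]acetate
Conditions: H2 (1 atm), 10% Pd/C, EtOAc–MeOH, rt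
Reagents that add atoms: none
Why: Hydrogenolysis of the benzyl aryl ether should free the single phenol (future O1) while the ester, the methyl ethers and the diaryl ether stay intact.

Step 5
Reactants: 8 4-methoxyphenylacetic acid
Product: 9 tert-butyl (4-methoxyphenyl)acetate
Conditions: tert-butyl 2,2,2-trichloroacetimidate, BF3·Et2O (cat.), CH2Cl2–cyclohexane, rt
Reagents that add atoms: tert-butyl 2,2,2-trichloroacetimidate, CC(C)(C)OC(=N)C(Cl)(Cl)Cl
Why: Acid-catalysed O-alkylation of the carboxylic acid by the imidate gives a tert-butyl ester, chosen because it can later be cleaved by acid without touching the methyl ester of the other fragment.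

Step 6
Reactants: 9 tert-butyl (4-methoxyphenyl)acetate
Product: 10 tert-butyl (Z)-3-hydroxy-2-(4-methoxyphenyl)prop-2-enoate (enol form of the α-formyl ester)
Conditions: HCO2Et, KOt-Bu, THF, 0 °C → rt; then 1 M HCl
Reagents that add atoms: ethyl formate, CCOC=O
Why: Crossed Claisen condensation (C-formylation) of the arylacetate enolate with ethyl formate is driven by formation of the stabilised enolate, and the hindered tert-butyl ester should resist transesterification.

Step 7
Reactants: 10 tert-butyl (Z)-3-hydroxy-2-(4-methoxyphenyl)prop-2-enoate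
Product: 11 tert-butyl (Z)-2-(4-methoxyphenyl)-3-{[(4-methylphenyl)sulfonyl]oxy}prop-2-enoate
Conditions: TsCl, N-methylimidazole, LiOH, MeCN, 0 °C → rt
Reagents that add atoms: p-toluenesulfonyl chloride, Cc1ccc(cc1)S(Cl)(=O)=O
Why: O-sulfonylation of the lithium-chelated enolate, with N-methylimidazole as sulfonyl-transfer agent, should hold the enolate oxygen cis to the ester carbonyl and so give the Z enol tosylate.

Step 8
Reactants: 7 methyl [4-(2-hydroxy-4,6-dimethoxyphenoxy)phenyl]acetate, 11 tert-butyl (Z)-2-(4-methoxyphenyl)-3-{[(4-methylphenyl)sulfonyl]oxy}prop-2-enoate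
Product: 12 tert-butyl (Z)-3-{2-[4-(2-methoxy-2-oxoethyl)phenoxy]-3,5-dimethoxyphenoxy}-2-(4-methoxyphenyl)prop-2-enoate
Conditions: Cs2CO3, MeCN, rt → 40 °C
Reagents that add atoms: none
Why: Nucleophilic vinylic substitution (conjugate addition–elimination) of the phenoxide at the β-carbon of the enol tosylate is expected to go with retention of the double-bond geometry and to put the O1–C2 bond in place.

Step 9
Reactants: 12 tert-butyl (Z)-3-{2-[4-(2-methoxy-2-oxoethyl)phenoxy]-3,5-dimethoxyphenoxy}-2-(4-methoxyphenyl)prop-2-enoate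
Product: 13 (Z)-3-{2-[4-(2-methoxy-2-oxoethyl)phenoxy]-3,5-dimethoxyphenoxy}-2-(4-methoxyphenyl)prop-2-enoic acid
Conditions: CF3CO2H, anisole, CH2Cl2, 0 °C → rt
Reagents that add atoms: none
Why: Acidolysis of the tert-butyl ester with loss of isobutylene (anisole as cation scavenger) should leave the methyl ester and the aryl enol ether untouched under anhydrous conditions.

Step 10
Reactants: 13 (Z)-3-{2-[4-(2-methoxy-2-oxoethyl)phenoxy]-3,5-dimethoxyphenoxy}-2-(4-methoxyphenyl)prop-2-enoic acid
Product: 14 methyl (4-{[5,7-dimethoxy-3-(4-methoxyphenyl)-4-oxo-4H-chromen-8-yl]oxy}phenyl)acetate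
Conditions: P2O5 in CH3SO3H (Eaton's reagent), 25 → 40 °C
Reagents that add atoms: none
Why: P2O5 in CH3SO3H should dehydrate the carboxylic acid to an acylium ion (or its mixed anhydride) held cis to the enol ether oxygen, which attacks the ring A carbon ortho to that oxygen, and loss of a proton rearomatises the ring and leaves the 4-pyranone with the new C4–C4a bond. The closest known reaction is the acid-mediated intramolecular Friedel–Crafts cyclisation of 3-aryloxyacrylic acids to chromones. Ring C closes by a six-membered (6-exo) attack of an arene carbon on the acyl carbon. No stereocentre is created. The step needs site selectivity, which is secured because the carbon attacked is the only unsubstituted position ortho to the enol ether oxygen and is activated by one ortho and one para methoxy group, while ring B and the phenoxy ring cannot reach the acyl carbon through a six-membered transition state, so only the 8-aryloxy pattern can form. It also needs the acid cis to the aryloxy group, which the Z geometry provides and which any E isomer should regain by reversible C-protonation of the enol ether in the strong acid, and the methyl ester and methyl ethers should tolerate the mild temperature.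

Step 11
Reactants: 14 methyl (4-{[5,7-dimethoxy-3-(4-methoxyphenyl)-4-oxo-4H-chromen-8-yl]oxy}phenyl)acetate
Product: 15 (4-{[5,7-dimethoxy-3-(4-methoxyphenyl)-4-oxo-4H-chromen-8-yl]oxy}phenyl)acetic acid
Conditions: 6 M HCl, 1,4-dioxane, 90 °C
Reagents that add atoms: water, O
Why: Acid-catalysed ester hydrolysis is chosen because the 2-unsubstituted chromone is stable to aqueous acid but prone to ring opening by hydroxide at C2.

Step 12
Reactants: 16 3,5-dimethoxyphenol
Product: 17 2-chloro-3,5-dimethoxyphenol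
Conditions: SO2Cl2 (1.0 equiv), CHCl3, 0 °C; chromatography
Reagents that add atoms: sulfuryl chloride, O=S(=O)(Cl)Cl
Why: Electrophilic aromatic chlorination of the activated phenol at one of its two equivalent positions ortho to the hydroxyl should give the 2-chloro isomer, which is separated from the 4-chloro isomer by chromatography.

Step 13
Reactants: 15 (4-{[5,7-dimethoxy-3-(4-methoxyphenyl)-4-oxo-4H-chromen-8-yl]oxy}phenyl)acetic acid, 17 2-chloro-3,5-dimethoxyphenol (excess)
Product: 18 1-(3-chloro-2-hydroxy-4,6-dimethoxyphenyl)-2-(4-{[5,7-dimethoxy-3-(4-methoxyphenyl)-4-oxo-4H-chromen-8-yl]oxy}phenyl)ethan-1-one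
Conditions: BF3·Et2O (as solvent), 85 °C; then aq. NaOAc
Reagents that add atoms: none
Why: BF3-promoted Friedel–Crafts (Fries-type) C-acylation of the phenol ortho to its free hydroxyl and para to a methoxy group should give the 2-hydroxydeoxybenzoin in which the hydroxyl, the future O1, sits next to the chlorinated carbon.

Step 14
Reactants: 18 1-(3-chloro-2-hydroxy-4,6-dimethoxyphenyl)-2-(4-{[5,7-dimethoxy-3-(4-methoxyphenyl)-4-oxo-4H-chromen-8-yl]oxy}phenyl)ethan-1-one
Product: 20 8-chloro-3-(4-{[5,7-dimethoxy-3-(4-methoxyphenyl)-4-oxo-4H-chromen-8-yl]oxy}phenyl)-5,7-dimethoxy-4H-chromen-4-one, via enaminone 19 (not isolated)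
Conditions: Me2NCH(OMe)2, toluene, 100 °C
Reagents that add atoms: N,N-dimethylformamide dimethyl acetal, COC(OC)N(C)C
Why: Deoxybenzoin-to-isoflavone annulation, in which the benzylic methylene condenses with the amide acetal to the enaminone and the only hydroxyl present, the one next to C–Cl, closes by addition–elimination with loss of dimethylamine.

Step 15
Reactants: 20 8-chloro-3-(4-{[5,7-dimethoxy-3-(4-methoxyphenyl)-4-oxo-4H-chromen-8-yl]oxy}phenyl)-5,7-dimethoxy-4H-chromen-4-one
Product: 21 8-chloro-3-(4-{[5,7-dihydroxy-3-(4-hydroxyphenyl)-4-oxo-4H-chromen-8-yl]oxy}phenyl)-5,7-dihydroxy-4H-chromen-4-one (the target)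
Conditions: BBr3 (excess), CH2Cl2, −78 °C → rt; then MeOH, H2O
Reagents that add atoms: none
Why: Lewis acid ether cleavage, in which BBr3 coordinates each methoxy oxygen and bromide removes the methyl group by SN2, should free all five phenols while the diaryl ether, the aryl chloride and both chromone rings are inert.

**Compound list**
1 | 2-hydroxy-4,6-dimethoxybenzaldehyde | COc1cc(O)c(C=O)c(OC)c1 | starting material
2 | 2-(benzyloxy)-4,6-dimethoxybenzaldehyde | COc1cc(OCc2ccccc2)c(C=O)c(OC)c1 | intermediate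
3 | 2-(benzyloxy)-4,6-dimethoxyphenyl formate (not isolated) | COc1cc(OCc2ccccc2)c(OC=O)c(OC)c1 | intermediate
4 | 2-(benzyloxy)-4,6-dimethoxyphenol | COc1cc(OCc2ccccc2)c(O)c(OC)c1 | intermediate
5 | methyl (4-iodophenyl)acetate | COC(=O)Cc1ccc(I)cc1 | starting material
6 | methyl {4-[2-(benzyloxy)-4,6-dimethoxyphenoxy]phenyl}acetate | COC(=O)Cc1ccc(Oc2c(OCc3ccccc3)cc(OC)cc2OC)cc1 | intermediate
7 | methyl [4-(2-hydroxy-4,6-dimethoxyphenoxy)phenyl]acetate | COC(=O)Cc1ccc(Oc2c(O)cc(OC)cc2OC)cc1 | intermediate
8 | 4-methoxyphenylacetic acid | COc1ccc(CC(=O)O)cc1 | starting material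
9 | tert-butyl (4-methoxyphenyl)acetate | COc1ccc(CC(=O)OC(C)(C)C)cc1 | intermediate
10 | tert-butyl (Z)-3-hydroxy-2-(4-methoxyphenyl)prop-2-enoate | CC(C)(C)OC(=O)/C(=C\O)c1ccc(OC)cc1 | intermediate
11 | tert-butyl (Z)-2-(4-methoxyphenyl)-3-{[(4-methylphenyl)sulfonyl]oxy}prop-2-enoate | CC(C)(C)OC(=O)/C(=C\OS(=O)(=O)c1ccc(C)cc1)c1ccc(OC)cc1 | intermediate
12 | tert-butyl (Z)-3-{2-[4-(2-methoxy-2-oxoethyl)phenoxy]-3,5-dimethoxyphenoxy}-2-(4-methoxyphenyl)prop-2-enoate | CC(C)(C)OC(=O)/C(=C\Oc1cc(OC)cc(OC)c1Oc1ccc(CC(=O)OC)cc1)c1ccc(OC)cc1 | intermediate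
13 | (Z)-3-{2-[4-(2-methoxy-2-oxoethyl)phenoxy]-3,5-dimethoxyphenoxy}-2-(4-methoxyphenyl)prop-2-enoic acid | OC(=O)/C(=C\Oc1cc(OC)cc(OC)c1Oc1ccc(CC(=O)OC)cc1)c1ccc(OC)cc1 | intermediate
14 | methyl (4-{[5,7-dimethoxy-3-(4-methoxyphenyl)-4-oxo-4H-chromen-8-yl]oxy}phenyl)acetate | COC(=O)Cc1ccc(Oc2c(OC)cc(OC)c3c(=O)c(-c4ccc(OC)cc4)coc23)cc1 | intermediate
15 | (4-{[5,7-dimethoxy-3-(4-methoxyphenyl)-4-oxo-4H-chromen-8-yl]oxy}phenyl)acetic acid | OC(=O)Cc1ccc(Oc2c(OC)cc(OC)c3c(=O)c(-c4ccc(OC)cc4)coc23)cc1 | intermediate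
16 | 3,5-dimethoxyphenol | COc1cc(O)cc(OC)c1 | starting material
17 | 2-chloro-3,5-dimethoxyphenol | COc1cc(O)c(Cl)c(OC)c1 | intermediate
18 | 1-(3-chloro-2-hydroxy-4,6-dimethoxyphenyl)-2-(4-{[5,7-dimethoxy-3-(4-methoxyphenyl)-4-oxo-4H-chromen-8-yl]oxy}phenyl)ethan-1-one | COc1cc(OC)c(C(=O)Cc2ccc(Oc3c(OC)cc(OC)c4c(=O)c(-c5ccc(OC)cc5)coc34)cc2)c(O)c1Cl | intermediate
19 | (E)-1-(3-chloro-2-hydroxy-4,6-dimethoxyphenyl)-3-(dimethylamino)-2-(4-{[5,7-dimethoxy-3-(4-methoxyphenyl)-4-oxo-4H-chromen-8-yl]oxy}phenyl)prop-2-en-1-one (not isolated) | COc1cc(OC)c(C(=O)/C(=C/N(C)C)c2ccc(Oc3c(OC)cc(OC)c4c(=O)c(-c5ccc(OC)cc5)coc34)cc2)c(O)c1Cl | intermediate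
20 | 8-chloro-3-(4-{[5,7-dimethoxy-3-(4-methoxyphenyl)-4-oxo-4H-chromen-8-yl]oxy}phenyl)-5,7-dimethoxy-4H-chromen-4-one | O=c1c(-c2ccc(Oc3c(OC)cc(OC)c4c(=O)c(-c5ccc(OC)cc5)coc34)cc2)coc2c(Cl)c(OC)cc(OC)c12 | intermediate
21 | 8-chloro-3-(4-{[5,7-dihydroxy-3-(4-hydroxyphenyl)-4-oxo-4H-chromen-8-yl]oxy}phenyl)-5,7-dihydroxy-4H-chromen-4-one | O=c1c(-c2ccc(Oc3c(O)cc(O)c4c(=O)c(-c5ccc(O)cc5)coc34)cc2)coc2c(Cl)c(O)cc(O)c12 | target

**Totals**
Total step count: 15.
Longest linear sequence: 11 steps (steps 1–4, 8–11 and 13–15, from compound 1).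

**Steps most likely to fail**

Step 13. C-acylation of the deactivated chlorophenol may be slow, so that the advanced acid condenses with the still nucleophilic C6 of its own ring A, loses its 5-methoxy group in hot BF3·Et2O, or acylates para to the hydroxyl. The fallback separates the joining of the fragments from the C–C bond formation. Setting out from 15 and 17, the two are first coupled under mild conditions (EDC·HCl, DMAP, CH2Cl2, rt) to the aryl ester 2-chloro-3,5-dimethoxyphenyl (4-{[5,7-dimethoxy-3-(4-methoxyphenyl)-4-oxo-4H-chromen-8-yl]oxy}phenyl)acetate F1. The acyl group is then moved from oxygen to the ortho carbon by a Lewis acid Fries rearrangement (TiCl4, 1,2-dichloroethane, 60 °C), in which the titanium chelate favours the ortho-hydroxy ketone. This comes back to the route at 18.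

Step 8. The phenoxide may attack sulfur of the enol tosylate (sulfonyl transfer) instead of the β-carbon, or the geometry may be lost in a long-lived α-aryl ester enolate. The fallback runs the same ring closure at the saturated oxidation level.
- Setting out from 9, α-methylenation ((CH2O)n, K2CO3, Bu4NI, toluene, 80 °C) should give tert-butyl 2-(4-methoxyphenyl)prop-2-enoate F2.
- Oxa-Michael addition of phenol 7 (Cs2CO3 cat., MeCN, rt) should give racemic tert-butyl 3-{2-[4-(2-methoxy-2-oxoethyl)phenoxy]-3,5-dimethoxyphenoxy}-2-(4-methoxyphenyl)propanoate F3.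
- Acidolysis (CF3CO2H, CH2Cl2) should give racemic 3-{2-[4-(2-methoxy-2-oxoethyl)phenoxy]-3,5-dimethoxyphenoxy}-2-(4-methoxyphenyl)propanoic acid F4.
- P2O5 in CH3SO3H should close ring C by the same C4–C4a acylation to the racemic isoflavanone methyl (4-{[5,7-dimethoxy-3-(4-methoxyphenyl)-4-oxo-3,4-dihydro-2H-chromen-8-yl]oxy}phenyl)acetate F5.
- Dehydrogenation of C2–C3 with DDQ in 1,4-dioxane at reflux removes the transient stereocentre and comes back to the route at 14.

Step 10. Protonation of the enol ether carbon followed by loss of the phenol (retro-addition), or sulfonation and oligomerisation of the electron-rich ring A in the strongly acidic medium, may outpace ring closure. The fallback forms C4–C4a first and O1–C2 last. Setting out from 7 and 8, Friedel–Crafts acylation in BF3·Et2O at 85 °C ortho to the only hydroxyl should give the deoxybenzoin methyl (4-{2-hydroxy-4,6-dimethoxy-3-[(4-methoxyphenyl)acetyl]phenoxy}phenyl)acetate F6. Heating with N,N-dimethylformamide dimethyl acetal in toluene should form the enaminone methyl (4-{3-[(E)-3-(dimethylamino)-2-(4-methoxyphenyl)prop-2-enoyl]-2-hydroxy-4,6-dimethoxyphenoxy}phenyl)acetate F7, which closes with loss of dimethylamine. This comes back to the route at 14, and the regiochemistry stays fixed because 7 has a single hydroxyl.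

**Further compounds**
F1 | step 13 | 2-chloro-3,5-dimethoxyphenyl (4-{[5,7-dimethoxy-3-(4-methoxyphenyl)-4-oxo-4H-chromen-8-yl]oxy}phenyl)acetate | COc1cc(OC)c(Cl)c(OC(=O)Cc2ccc(Oc3c(OC)cc(OC)c4c(=O)c(-c5ccc(OC)cc5)coc34)cc2)c1
F2 | step 8 | tert-butyl 2-(4-methoxyphenyl)prop-2-enoate | C=C(C(=O)OC(C)(C)C)c1ccc(OC)cc1
F3 | step 8 | tert-butyl 3-{2-[4-(2-methoxy-2-oxoethyl)phenoxy]-3,5-dimethoxyphenoxy}-2-(4-methoxyphenyl)propanoate (racemic) | CC(C)(C)OC(=O)C(COc1cc(OC)cc(OC)c1Oc1ccc(CC(=O)OC)cc1)c1ccc(OC)cc1
F4 | step 8 | 3-{2-[4-(2-methoxy-2-oxoethyl)phenoxy]-3,5-dimethoxyphenoxy}-2-(4-methoxyphenyl)propanoic acid (racemic) | OC(=O)C(COc1cc(OC)cc(OC)c1Oc1ccc(CC(=O)OC)cc1)c1ccc(OC)cc1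
F5 | step 8 | methyl (4-{[5,7-dimethoxy-3-(4-methoxyphenyl)-4-oxo-3,4-dihydro-2H-chromen-8-yl]oxy}phenyl)acetate (racemic) | COC(=O)Cc1ccc(Oc2c(OC)cc(OC)c3C(=O)C(c4ccc(OC)cc4)COc23)cc1
F6 | step 10 | methyl (4-{2-hydroxy-4,6-dimethoxy-3-[(4-methoxyphenyl)acetyl]phenoxy}phenyl)acetate | COC(=O)Cc1ccc(Oc2c(O)c(C(=O)Cc3ccc(OC)cc3)c(OC)cc2OC)cc1
F7 | step 10 | methyl (4-{3-[(E)-3-(dimethylamino)-2-(4-methoxyphenyl)prop-2-enoyl]-2-hydroxy-4,6-dimethoxyphenoxy}phenyl)acetate | COC(=O)Cc1ccc(Oc2c(O)c(C(=O)/C(=C/N(C)C)c3ccc(OC)cc3)c(OC)cc2OC)cc1
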